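**Plan** (flavone numbering: O1, C2, C3, C4, C4a, C5–C8, C8a; ring B primed)
1. Retrosynthesis: the O5 methyl group, the O4' allyl group and the C3–O bond are taken off first; ring C is then cut at C4–C4a (acylation) and at O1–C2 (phenol-to-alkyne addition).
2. Ring A gives up its prenyl group at C8 (Claisen rearrangement of an O-bound 1,1-dimethylallyl unit); ring B gives up its alkyne at C1'–C2 (Sonogashira coupling).
3. Forward: rings A and B are bought as benzenes, the two halves are joined through O1–C2, and ring C is the only ring built, closing last at C4–C4a.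
4. Enabling feature: in the open precursor, C4a of ring A is ortho to O1, ortho to the C5 oxygen and para to the C7 oxygen, and it is the only unsubstituted carbon next to O1 because C8 already carries the prenyl group.
5. Stereochemistry: the target has no stereocentre; the only geometric element is the C2=C3 double bond of the open precursor, set Z by anti addition and absorbed into the pyranone.

Key step: step 8

Remark: the target is achiral, so no enantiocontrol is needed; compounds 11–13 are drawn as the Z isomers expected from anti addition, and any E isomer is expected to converge in the ring closure.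

**Step 1**
Reactants: 1 3,5-dimethoxyphenol; 2 3-chloro-3-methylbut-1-yne
Product: 3 1,3-dimethoxy-5-[(2-methylbut-3-yn-2-yl)oxy]benzene
Conditions: CuCl2·2H2O (cat.), DBU, MeCN, 0 °C
Reagents that add atoms: none
Why: Copper-catalysed propargylic substitution of a tertiary propargylic chloride by a phenol is the standard entry to aryl 1,1-dimethylpropargyl ethers and should favour O- over C-alkylation at 0 °C.

**Step 2**
Reactants: 3 1,3-dimethoxy-5-[(2-methylbut-3-yn-2-yl)oxy]benzene
Product: 4 1,3-dimethoxy-5-[(2-methylbut-3-en-2-yl)oxy]benzene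
Conditions: H2 (1 atm), Lindlar catalyst, quinoline, EtOAc, rt
Reagents that add atoms: none
Why: Lindlar semihydrogenation of a terminal alkyne should stop at the vinyl group, since the poisoned catalyst neither reduces the alkene nor cleaves the tertiary allylic ether.

**Step 3**
Reactants: 4 1,3-dimethoxy-5-[(2-methylbut-3-en-2-yl)oxy]benzene
Product: 6 3,5-dimethoxy-2-(3-methylbut-2-en-1-yl)phenol, via ortho-dienone 5 (not isolated)
Conditions: PhNEt2, 130 °C
Reagents that add atoms: none
Why: The aromatic Claisen rearrangement ([3,3] shift) delivers the 1,1-dimethylallyl unit with allylic inversion as a linear prenyl group to an ortho carbon, the two ortho carbons being equivalent by symmetry, and dienone 5 tautomerises to the phenol while the basic solvent suppresses chroman formation.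

**Step 4**
Reactants: 7 4-iodophenol
Product: 8 1-iodo-4-(prop-2-en-1-yloxy)benzene
Conditions: allyl bromide, K2CO3, acetone, reflux
Reagents that add atoms: allyl bromide, C=CCBr
Why: Williamson ether synthesis (SN2 of the phenoxide on allyl bromide) is routine for 4-iodophenol.

**Step 5**
Reactants: 8 1-iodo-4-(prop-2-en-1-yloxy)benzene; 9 ethyl propiolate
Product: 10 ethyl 3-[4-(prop-2-en-1-yloxy)phenyl]prop-2-ynoate
Conditions: PdCl2(PPh3)2 (cat.), CuI (cat.), K2CO3, THF, 60 °C
Reagents that add atoms: none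
Why: Sonogashira coupling of an aryl iodide with ethyl propiolate should proceed under amine-free carbonate conditions, which avoid conjugate addition of an amine to the propiolate, while oxidative addition into C–I outpaces any ionisation of the allyl aryl ether.

**Step 6**
Reactants: 6 3,5-dimethoxy-2-(3-methylbut-2-en-1-yl)phenol; 10 ethyl 3-[4-(prop-2-en-1-yloxy)phenyl]prop-2-ynoate
Product: 11 ethyl (2Z)-3-[3,5-dimethoxy-2-(3-methylbut-2-en-1-yl)phenoxy]-3-[4-(prop-2-en-1-yloxy)phenyl]prop-2-enoate
Conditions: Cs2CO3 (0.5 equiv), DMF, 80 °C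
Reagents that add atoms: none
Why: Base-mediated oxa-Michael addition of a phenoxide to an arylpropiolate, the first stage of the Ruhemann flavone synthesis, forms O1–C2; anti addition should place the aryloxy group cis to the ester, and the base is regenerated when the vinyl anion is reprotonated.

**Step 7**
Reactants: 11 ethyl (2Z)-3-[3,5-dimethoxy-2-(3-methylbut-2-en-1-yl)phenoxy]-3-[4-(prop-2-en-1-yloxy)phenyl]prop-2-enoate
Product: 12 (2Z)-3-[3,5-dimethoxy-2-(3-methylbut-2-en-1-yl)phenoxy]-3-[4-(prop-2-en-1-yloxy)phenyl]prop-2-enoic acid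
Conditions: LiOH, THF/H2O, rt → 40 °C; then 1 M HCl to pH 3, 0 °C
Reagents that add atoms: lithium hydroxide, [Li+].[OH-]
Why: Saponification of the ethyl ester should leave the vinylogous carbonate intact at moderate temperature, and brief cold acidification frees the acid without touching the prenyl group.

**Step 8**
Reactants: 12 (2Z)-3-[3,5-dimethoxy-2-(3-methylbut-2-en-1-yl)phenoxy]-3-[4-(prop-2-en-1-yloxy)phenyl]prop-2-enoic acid
Product: 14 5,7-dimethoxy-8-(3-methylbut-2-en-1-yl)-2-[4-(prop-2-en-1-yloxy)phenyl]-4H-chromen-4-one, via acid chloride 13 (not isolated)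
Conditions: (i) 1-chloro-N,N,2-trimethylprop-1-en-1-amine (1.0 equiv), CH2Cl2, 0 °C → rt; (ii) AgOTf, 2,6-di-tert-butyl-4-methylpyridine, CH2Cl2, −40 → 0 °C
Reagents that add atoms: 1-chloro-N,N,2-trimethylprop-1-en-1-amine, CC(C)=C(Cl)N(C)C (supplies the chlorine of 13 only; no reagent atom remains in 14)
Why: The α-chloroenamine turns the acid into acid chloride 13 without releasing HCl, and silver triflate then abstracts chloride to give an acylium ion (acyl triflate) stabilised by the lone pair of O1 through C2=C3. C4a attacks this electrophile and the hindered pyridine takes the proton from the Wheland intermediate, so the medium should never become acidic enough to protonate the prenyl or allyl double bond. The closest known reaction type is the Ruhemann flavone synthesis, the intramolecular Friedel–Crafts acylation of a β-aryloxycinnamoyl chloride, here run with silver-triflate activation of the acyl chloride. Ring C, the six-membered pyranone, closes by formation of C4–C4a in a 6-exo mode with respect to the acyl C=O, the arene bond C4a–C8a lying inside the new ring. No stereocentre is formed; the step needs site selectivity for C4a, which is secured because C4a is the only free carbon ortho to O1 (C8 is blocked by the prenyl group), C6 cannot reach the acyl carbon, C4a is activated by the ortho C5 and para C7 methoxy groups, and attack by either alkene would need a medium ring. Any E isomer should equilibrate with the Z form in the O1-stabilised cation, where C2–C3 has single-bond character, so both geometries lead to 14.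

**Step 9**
Reactants: 14 5,7-dimethoxy-8-(3-methylbut-2-en-1-yl)-2-[4-(prop-2-en-1-yloxy)phenyl]-4H-chromen-4-one
Product: 17 3-hydroxy-5,7-dimethoxy-8-(3-methylbut-2-en-1-yl)-2-[4-(prop-2-en-1-yloxy)phenyl]-4H-chromen-4-one, via 3-lithioflavone 15 (not isolated), via dimethyl flavon-3-ylboronate 16 (not isolated)
Conditions: LDA, THF, −78 °C; B(OMe)3, −78 → 0 °C; 30% aq. H2O2, 0 °C → rt
Reagents that add atoms: lithium diisopropylamide, [Li+].CC(C)[N-]C(C)C (lithium of 15); trimethyl borate, COB(OC)OC (boron and two methoxy groups of 16); hydrogen peroxide, OO (the C3 oxygen of 17)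
Why: Carbonyl-directed lithiation of a flavone at C3, borylation and oxidation of the C–B bond is an established route from alkoxyflavones to flavonols; keeping −78 °C until the borate is added prevents ring opening of the 3-lithio species, and aqueous peroxide without added acid should not epoxidise the isolated double bonds.

**Step 10**
Reactants: 17 3-hydroxy-5,7-dimethoxy-8-(3-methylbut-2-en-1-yl)-2-[4-(prop-2-en-1-yloxy)phenyl]-4H-chromen-4-one
Product: 18 3-hydroxy-2-(4-hydroxyphenyl)-5,7-dimethoxy-8-(3-methylbut-2-en-1-yl)-4H-chromen-4-one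
Conditions: Pd(PPh3)4 (cat.), morpholine, THF, rt
Reagents that add atoms: none
Why: Palladium(0)-catalysed deallylation (Tsuji–Trost type) ionises only the allyl aryl ether to a π-allyl complex that morpholine intercepts, whereas the prenyl group has no leaving group and the methyl ethers are inert.

**Step 11**
Reactants: 18 3-hydroxy-2-(4-hydroxyphenyl)-5,7-dimethoxy-8-(3-methylbut-2-en-1-yl)-4H-chromen-4-one
Product: 19 isoanhydroicaritin, 3,5-dihydroxy-2-(4-hydroxyphenyl)-7-methoxy-8-(3-methylbut-2-en-1-yl)-4H-chromen-4-one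
Conditions: MgI2·OEt2 (excess), THF, 60 °C; aqueous work-up
Reagents that add atoms: none
Why: In this chelation-directed ether cleavage, magnesium bridges the C4 carbonyl and the peri C5 methoxy oxygen so that iodide removes only that methyl group by SN2; the C7 methyl ether cannot chelate, and this non-protic reagent type is used for 5-methoxy-8-prenylflavanones without harm to the prenyl group.

**Compound list**
1 | 3,5-dimethoxyphenol | COc1cc(O)cc(OC)c1 | starting material
2 | 3-chloro-3-methylbut-1-yne | CC(C)(Cl)C#C | starting material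
3 | 1,3-dimethoxy-5-[(2-methylbut-3-yn-2-yl)oxy]benzene | COc1cc(OC)cc(OC(C)(C)C#C)c1 | intermediate
4 | 1,3-dimethoxy-5-[(2-methylbut-3-en-2-yl)oxy]benzene | COc1cc(OC)cc(OC(C)(C)C=C)c1 | intermediate
5 | 3,5-dimethoxy-6-(3-methylbut-2-en-1-yl)cyclohexa-2,4-dien-1-one (ortho-dienone, formed in the flask) | O=C1C=C(OC)C=C(OC)C1CC=C(C)C | intermediate
6 | 3,5-dimethoxy-2-(3-methylbut-2-en-1-yl)phenol | COc1cc(O)c(CC=C(C)C)c(OC)c1 | intermediate
7 | 4-iodophenol | Oc1ccc(I)cc1 | starting material
8 | 1-iodo-4-(prop-2-en-1-yloxy)benzene | C=CCOc1ccc(I)cc1 | intermediate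
9 | ethyl propiolate | C#CC(=O)OCC | starting material
10 | ethyl 3-[4-(prop-2-en-1-yloxy)phenyl]prop-2-ynoate | C=CCOc1ccc(C#CC(=O)OCC)cc1 | intermediate
11 | ethyl (2Z)-3-[3,5-dimethoxy-2-(3-methylbut-2-en-1-yl)phenoxy]-3-[4-(prop-2-en-1-yloxy)phenyl]prop-2-enoate | CCOC(=O)/C=C(/c1ccc(OCC=C)cc1)Oc1cc(OC)cc(OC)c1CC=C(C)C | intermediate
12 | (2Z)-3-[3,5-dimethoxy-2-(3-methylbut-2-en-1-yl)phenoxy]-3-[4-(prop-2-en-1-yloxy)phenyl]prop-2-enoic acid | O=C(O)/C=C(/c1ccc(OCC=C)cc1)Oc1cc(OC)cc(OC)c1CC=C(C)C | intermediate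
13 | (2Z)-3-[3,5-dimethoxy-2-(3-methylbut-2-en-1-yl)phenoxy]-3-[4-(prop-2-en-1-yloxy)phenyl]prop-2-enoyl chloride (formed in the flask) | O=C(Cl)/C=C(/c1ccc(OCC=C)cc1)Oc1cc(OC)cc(OC)c1CC=C(C)C | intermediate
14 | 5,7-dimethoxy-8-(3-methylbut-2-en-1-yl)-2-[4-(prop-2-en-1-yloxy)phenyl]-4H-chromen-4-one | C=CCOc1ccc(-c2cc(=O)c3c(OC)cc(OC)c(CC=C(C)C)c3o2)cc1 | intermediate
15 | [5,7-dimethoxy-8-(3-methylbut-2-en-1-yl)-4-oxo-2-[4-(prop-2-en-1-yloxy)phenyl]-4H-chromen-3-yl]lithium (formed in the flask) | C=CCOc1ccc(-c2oc3c(CC=C(C)C)c(OC)cc(OC)c3c(=O)c2[Li])cc1 | intermediate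
16 | dimethyl [5,7-dimethoxy-8-(3-methylbut-2-en-1-yl)-4-oxo-2-[4-(prop-2-en-1-yloxy)phenyl]-4H-chromen-3-yl]boronate (formed in the flask) | C=CCOc1ccc(-c2oc3c(CC=C(C)C)c(OC)cc(OC)c3c(=O)c2B(OC)OC)cc1 | intermediate
17 | 3-hydroxy-5,7-dimethoxy-8-(3-methylbut-2-en-1-yl)-2-[4-(prop-2-en-1-yloxy)phenyl]-4H-chromen-4-one | C=CCOc1ccc(-c2oc3c(CC=C(C)C)c(OC)cc(OC)c3c(=O)c2O)cc1 | intermediate
18 | 3-hydroxy-2-(4-hydroxyphenyl)-5,7-dimethoxy-8-(3-methylbut-2-en-1-yl)-4H-chromen-4-one | CC(C)=CCc1c(OC)cc(OC)c2c(=O)c(O)c(-c3ccc(O)cc3)oc12 | intermediate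
19 | isoanhydroicaritin, 3,5-dihydroxy-2-(4-hydroxyphenyl)-7-methoxy-8-(3-methylbut-2-en-1-yl)-4H-chromen-4-one | COc1cc(O)c2c(=O)c(O)c(-c3ccc(O)cc3)oc2c1CC=C(C)C | target

**Totals**
Total step count: 11.
Longest linear sequence: 9 steps (steps 1, 2, 3, 6, 7, 8, 9, 10, 11).

**Steps most likely to fail**

Step 8. The acylation at C4a may be outrun by electrophilic attack on the prenyl double bond (cation formation and cyclisation onto a neighbouring oxygen, or addition of acid) or by decomposition of the activated acyl species. The fallback runs the same C4–C4a closure without the prenyl group and adds that group afterwards. It sets out from 1 and 10 and comes back at 14. Conjugate addition as in step 6 would give ethyl (2Z)-3-(3,5-dimethoxyphenoxy)-3-[4-(prop-2-en-1-yloxy)phenyl]prop-2-enoate F1, and saponification the corresponding (2Z)-3-(3,5-dimethoxyphenoxy)-3-[4-(prop-2-en-1-yloxy)phenyl]prop-2-enoic acid F2. Cyclodehydration with P2O5 in MeSO3H at rt, where both ortho positions are equivalent and no prenyl group is at risk, should give 5,7-dimethoxy-2-[4-(prop-2-en-1-yloxy)phenyl]-4H-chromen-4-one F3. Iodination with N-iodosuccinimide (cat. TFA, MeCN) should take C8, the less hindered of the two activated ring-A carbons since C6 lies between two methoxy groups, to give 8-iodo-5,7-dimethoxy-2-[4-(prop-2-en-1-yloxy)phenyl]-4H-chromen-4-one F4. Suzuki–Miyaura coupling of F4 with 3-methylbut-2-enylboronic acid pinacol ester (Pd with a bulky biarylphosphine chosen for the linear product, K3PO4, THF/H2O) would then return to 14.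

Step 6. Addition of the ortho-substituted, hindered phenoxide to the donor-substituted ynoate may be slow or reversible, with attack through ring carbon or cleavage of the ester competing. The fallback replaces conjugate addition by cross-coupling at a vinyl iodide. It sets out from 10 and comes back at 11. Hydroiodination of 10 (LiI, AcOH, 70 °C, anti addition) should give ethyl (2Z)-3-iodo-3-[4-(prop-2-en-1-yloxy)phenyl]prop-2-enoate F5. Copper-catalysed Ullmann-type coupling of F5 with phenol 6 (CuI, N,N-dimethylglycine, Cs2CO3, dioxane, 90 °C) proceeds with retention of alkene geometry and would give 11.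

Step 11. The 3-hydroxy-4-keto unit may sequester the magnesium, so that cleavage of the C5 methyl ether stalls or loses its preference over the C7 methyl ether. The fallback moves the peri-demethylation ahead of the C3 hydroxylation and carries O5 as an allyl ether. It sets out from 14 and comes back at 19. MgI2·OEt2 in THF should convert 14 into 5-hydroxy-7-methoxy-8-(3-methylbut-2-en-1-yl)-2-[4-(prop-2-en-1-yloxy)phenyl]-4H-chromen-4-one F6, where only the carbonyl/C5 site can chelate. Allylation (allyl bromide, K2CO3, DMF, 60 °C) would give 7-methoxy-8-(3-methylbut-2-en-1-yl)-5-(prop-2-en-1-yloxy)-2-[4-(prop-2-en-1-yloxy)phenyl]-4H-chromen-4-one F7. The sequence of step 9 would then pass through the 3-lithio derivative [7-methoxy-8-(3-methylbut-2-en-1-yl)-4-oxo-5-(prop-2-en-1-yloxy)-2-[4-(prop-2-en-1-yloxy)phenyl]-4H-chromen-3-yl]lithium F8 and the boronate dimethyl [7-methoxy-8-(3-methylbut-2-en-1-yl)-4-oxo-5-(prop-2-en-1-yloxy)-2-[4-(prop-2-en-1-yloxy)phenyl]-4H-chromen-3-yl]boronate F9 to 3-hydroxy-7-methoxy-8-(3-methylbut-2-en-1-yl)-5-(prop-2-en-1-yloxy)-2-[4-(prop-2-en-1-yloxy)phenyl]-4H-chromen-4-one F10. Removal of both allyl groups with Pd(PPh3)4 and morpholine would give 19 directly.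

**Further compounds**
F1 | step 8 | ethyl (2Z)-3-(3,5-dimethoxyphenoxy)-3-[4-(prop-2-en-1-yloxy)phenyl]prop-2-enoate | CCOC(=O)/C=C(/c1ccc(OCC=C)cc1)Oc1cc(OC)cc(OC)c1
F2 | step 8 | (2Z)-3-(3,5-dimethoxyphenoxy)-3-[4-(prop-2-en-1-yloxy)phenyl]prop-2-enoic acid | O=C(O)/C=C(/c1ccc(OCC=C)cc1)Oc1cc(OC)cc(OC)c1
F3 | step 8 | 5,7-dimethoxy-2-[4-(prop-2-en-1-yloxy)phenyl]-4H-chromen-4-one | C=CCOc1ccc(-c2cc(=O)c3c(OC)cc(OC)cc3o2)cc1
F4 | step 8 | 8-iodo-5,7-dimethoxy-2-[4-(prop-2-en-1-yloxy)phenyl]-4H-chromen-4-one | C=CCOc1ccc(-c2cc(=O)c3c(OC)cc(OC)c(I)c3o2)cc1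
F5 | step 6 | ethyl (2Z)-3-iodo-3-[4-(prop-2-en-1-yloxy)phenyl]prop-2-enoate | CCOC(=O)/C=C(/c1ccc(OCC=C)cc1)I
F6 | step 11 | 5-hydroxy-7-methoxy-8-(3-methylbut-2-en-1-yl)-2-[4-(prop-2-en-1-yloxy)phenyl]-4H-chromen-4-one | C=CCOc1ccc(-c2cc(=O)c3c(O)cc(OC)c(CC=C(C)C)c3o2)cc1
F7 | step 11 | 7-methoxy-8-(3-methylbut-2-en-1-yl)-5-(prop-2-en-1-yloxy)-2-[4-(prop-2-en-1-yloxy)phenyl]-4H-chromen-4-one | C=CCOc1ccc(-c2cc(=O)c3c(OCC=C)cc(OC)c(CC=C(C)C)c3o2)cc1
F8 | step 11 | [7-methoxy-8-(3-methylbut-2-en-1-yl)-4-oxo-5-(prop-2-en-1-yloxy)-2-[4-(prop-2-en-1-yloxy)phenyl]-4H-chromen-3-yl]lithium | C=CCOc1ccc(-c2oc3c(CC=C(C)C)c(OC)cc(OCC=C)c3c(=O)c2[Li])cc1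
F9 | step 11 | dimethyl [7-methoxy-8-(3-methylbut-2-en-1-yl)-4-oxo-5-(prop-2-en-1-yloxy)-2-[4-(prop-2-en-1-yloxy)phenyl]-4H-chromen-3-yl]boronate | C=CCOc1ccc(-c2oc3c(CC=C(C)C)c(OC)cc(OCC=C)c3c(=O)c2B(OC)OC)cc1
F10 | step 11 | 3-hydroxy-7-methoxy-8-(3-methylbut-2-en-1-yl)-5-(prop-2-en-1-yloxy)-2-[4-(prop-2-en-1-yloxy)phenyl]-4H-chromen-4-one | C=CCOc1ccc(-c2oc3c(CC=C(C)C)c(OC)cc(OCC=C)c3c(=O)c2O)cc1
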